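**Retrosynthetic overview**

- The strategy rests on the methyl-bearing allylic methine C(H)(CH3) that lies between one carbon of the trans-1,2-disubstituted cyclopropane (the only ring) and the E-CH=CH of the (E,E)-diene. The bond C(cyclopropyl)–C(H)(CH3) is disconnected as an anti-SN2′ substitution with alkene transposition.
- Nucleophile: a trans-cyclopropylcopper, made with retention from a cyclopropylstannane that already carries the acid chain masked as a dioxolane. Electrophile: an (S,Z)-configured bis-allylic picolinate CH3–CH=CH–CH(OPic)–CH=C(CH3)R.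
- The picolinate is built linearly from (R)-citronellal (remote methyl centre), trimethylsilylacetylene and but-2-ynoic acid. Its carbinol centre is set by asymmetric ynone reduction and relays chirality to the new methine.
- Ring order: the cyclopropane is made first, by ligand-controlled Simmons–Smith cyclopropanation of (E)-3-(tributylstannyl)prop-2-en-1-ol; no ring is formed afterwards.
- End game: alkyne desilylation and bromination, then acetal hydrolysis and oxidation of the aldehyde to the acid.

Key step: step 16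

Assumption: in the oxazaborolidine reduction of the ynone, the β,β-disubstituted alkenyl group is taken as the large and the propynyl group as the small ketone substituent; (E)-3-(tributylstannyl)prop-2-en-1-ol is taken as a purchasable reagent.

**Route**

Step 1
Reactants: 1 (R)-citronellal [(3R)-3,7-dimethyloct-6-enal]
Product: 2 (4R)-1,1-dibromo-4,8-dimethylnona-1,7-diene
Conditions: CBr4, PPh3, CH2Cl2, 0 °C
Reagents that add atoms: tetrabromomethane, BrC(Br)(Br)Br
Why: Corey–Fuchs dibromo-olefination of the aldehyde by the ylide formed in the flask; the stereocentre is β to the carbonyl and cannot epimerise, and the trisubstituted alkene is inert.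

Step 2
Reactants: 2 (4R)-1,1-dibromo-4,8-dimethylnona-1,7-diene
Product: 4 [(4R)-4,8-dimethylnon-7-en-1-yn-1-yl]tri(propan-2-yl)silane, via lithium acetylide 3 (not isolated)
Conditions: n-BuLi (2.2 equiv), THF, −78 → 0 °C; then TIPSOTf, −78 °C → rt
Reagents that add atoms: triisopropylsilyl trifluoromethanesulfonate, CC(C)[Si](OS(=O)(=O)C(F)(F)F)(C(C)C)C(C)C
Why: Second stage of the Corey–Fuchs sequence: elimination of HBr and bromine–lithium exchange give the lithium acetylide, which is silylated on carbon by the silyl triflate.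

Step 3
Reactants: 4 [(4R)-4,8-dimethylnon-7-en-1-yn-1-yl]tri(propan-2-yl)silane
Product: 6 (4R)-4-methyl-7-[tri(propan-2-yl)silyl]hept-6-yn-1-ol, via aldehyde 5 (not isolated)
Conditions: O3, CH2Cl2/MeOH, NaHCO3, −78 °C, stopped at the first blue tint; then NaBH4, −78 °C → rt
Reagents that add atoms: ozone, [O-][O+]=O
Why: Ozonolysis with borohydride work-up; the electron-rich trisubstituted alkene is cleaved much faster than the hindered silyl alkyne, so titration to the end point should leave the alkyne intact.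

Step 4
Reactants: 6 (4R)-4-methyl-7-[tri(propan-2-yl)silyl]hept-6-yn-1-ol
Product: 7 [(4R)-7-iodo-4-methylhept-1-yn-1-yl]tri(propan-2-yl)silane
Conditions: I2, PPh3, imidazole, CH2Cl2, 0 °C → rt
Reagents that add atoms: iodine, II
Why: Appel-type iodination (Garegg–Samuelsson conditions) of a primary alcohol by SN2 displacement of the alkoxyphosphonium ion.

Step 5
Reactants: 7 [(4R)-7-iodo-4-methylhept-1-yn-1-yl]tri(propan-2-yl)silane; 8 ethynyl(trimethyl)silane
Product: 10 trimethyl{(6R)-6-methyl-9-[tri(propan-2-yl)silyl]nona-1,8-diyn-1-yl}silane, via lithium trimethylsilylacetylide 9 (not isolated)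
Conditions: 8, n-BuLi, THF, −78 °C; then 7, DMPU, −78 °C → rt
Reagents that add atoms: none
Why: SN2 alkylation of a lithium acetylide by an unhindered primary iodide in the presence of a dipolar cosolvent; the silyl-capped alkyne of 7 has no acidic proton.

Step 6
Reactants: 10 trimethyl{(6R)-6-methyl-9-[tri(propan-2-yl)silyl]nona-1,8-diyn-1-yl}silane
Product: 11 [(4R)-4-methylnona-1,8-diyn-1-yl]tri(propan-2-yl)silane
Conditions: K2CO3, MeOH/THF, rt
Reagents that add atoms: none
Why: Base-mediated methanolysis cleaves the C(sp)–SiMe3 bond far faster than the hindered C(sp)–Si(i-Pr)3 bond, so only the trimethylsilyl group should leave.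

Step 7
Reactants: 11 [(4R)-4-methylnona-1,8-diyn-1-yl]tri(propan-2-yl)silane
Product: 13 [(4R,8E)-9-iodo-4,8-dimethylnon-8-en-1-yn-1-yl]tri(propan-2-yl)silane, via alkenylalane 12 (not isolated)
Conditions: AlMe3, Cp2ZrCl2 (0.3 equiv), H2O (1 equiv), CH2Cl2, −25 °C; then I2, THF, −25 → 0 °C
Reagents that add atoms: trimethylaluminium, C[Al](C)C; iodine, II
Why: Zirconium-catalysed methylalumination (Negishi carboalumination) adds CH3 and Al syn across the terminal alkyne with methyl on the internal carbon, and iodinolysis of the C–Al bond with retention gives the (E)-iodide, while the hindered internal silyl alkyne should not react.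

Step 8
Reactants: 14 but-2-ynoic acid
Product: 16 N-methoxy-N-methylbut-2-ynamide, via mixed anhydride 15 (not isolated)
Conditions: i-BuOCOCl, N-methylmorpholine, CH2Cl2, −15 °C; then MeNH(OMe)·HCl, N-methylmorpholine, −15 °C → rt
Reagents that add atoms: N,O-dimethylhydroxylamine hydrochloride, CNOC.Cl
Why: Weinreb amide formation through the mixed carbonic anhydride; the low temperature suppresses conjugate addition of the amine to the activated alkyne.

Step 9
Reactants: 13 [(4R,8E)-9-iodo-4,8-dimethylnon-8-en-1-yn-1-yl]tri(propan-2-yl)silane; 16 N-methoxy-N-methylbut-2-ynamide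
Product: 18 (5E,10R)-6,10-dimethyl-13-[tri(propan-2-yl)silyl]tridec-5-ene-2,12-diyn-4-one, via alkenyllithium 17 (not isolated)
Conditions: 13, t-BuLi (2.05 equiv), Et2O, −78 °C; then 16, −78 °C; inverse quench into cold aq. NaH2PO4
Reagents that add atoms: none
Why: Iodine–lithium exchange with retention of alkene geometry, then Weinreb ketone synthesis in which the chelated tetrahedral adduct prevents over-addition; the cold acidic quench keeps the released amine from adding to the ynone.

Step 10
Reactants: 18 (5E,10R)-6,10-dimethyl-13-[tri(propan-2-yl)silyl]tridec-5-ene-2,12-diyn-4-one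
Product: 19 (4R,5E,10R)-6,10-dimethyl-13-[tri(propan-2-yl)silyl]tridec-5-ene-2,12-diyn-4-ol
Conditions: (R)-2-methyl-CBS-oxazaborolidine (1.0 equiv), BH3·SMe2, THF, −30 °C; MeOH quench
Reagents that add atoms: none
Why: Corey–Bakshi–Shibata reduction, in which the (R)-oxazaborolidine delivers hydride to the ketone face defined by the large alkenyl and the small propynyl group, which should give the (4R) carbinol.

Step 11
Reactants: 19 (4R,5E,10R)-6,10-dimethyl-13-[tri(propan-2-yl)silyl]tridec-5-ene-2,12-diyn-4-ol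
Product: 20 (2Z,4S,5E,10R)-6,10-dimethyl-13-[tri(propan-2-yl)silyl]trideca-2,5-dien-12-yn-4-ol
Conditions: H2 (1 atm), Pd/CaCO3 poisoned with Pb(OAc)2 (Lindlar catalyst), quinoline, EtOAc/hexane, 0 °C → rt, stopped after one equivalent of H2
Reagents that add atoms: none
Why: Lindlar semi-hydrogenation adds H2 syn to the unhindered propynyl triple bond to give the Z-alkene while the triisopropylsilyl-capped alkyne and the trisubstituted alkene should be too hindered to compete; the descriptor changes from R to S only because the priorities change.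

Step 12
Reactants: 20 (2Z,4S,5E,10R)-6,10-dimethyl-13-[tri(propan-2-yl)silyl]trideca-2,5-dien-12-yn-4-ol
Product: 21 (2Z,4S,5E,10R)-6,10-dimethyl-13-[tri(propan-2-yl)silyl]trideca-2,5-dien-12-yn-4-yl pyridine-2-carboxylate
Conditions: pyridine-2-carboxylic acid, DCC, DMAP (cat.), CH2Cl2, 0 °C; used at once
Reagents that add atoms: pyridine-2-carboxylic acid, OC(=O)c1ccccn1
Why: Steglich esterification under neutral, cold conditions, which should avoid ionisation of the bis-allylic carbinol and leave its configuration untouched.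

Step 13
Reactants: 22 (2E)-3-(tributylstannyl)prop-2-en-1-ol
Product: 23 [(1S,2R)-2-(tributylstannyl)cyclopropyl]methanol
Conditions: Zn(CH2I)2·DME (from Et2Zn, CH2I2, DME), (4S,5S)-2-butyl-N,N,N′,N′-tetramethyl-1,3,2-dioxaborolane-4,5-dicarboxamide (1.2 equiv), CH2Cl2, −10 °C → rt; aq. NH4Cl, then aq. NaOH wash
Reagents that add atoms: diiodomethane, ICI
Why: Hydroxyl-directed asymmetric Simmons–Smith cyclopropanation in which the zinc alkoxide bound to the chiral dioxaborolane delivers CH2 to one alkene face; syn addition to the E-alkene keeps Sn and CH2OH trans, and the (4S,5S) ligand, the mirror image of the one that turns cinnamyl alcohol into the (1S,2S) cyclopropane, should give the (1S,2R) product.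

Step 14
Reactants: 23 [(1S,2R)-2-(tributylstannyl)cyclopropyl]methanol
Product: 24 [(1S,2R)-2-(tributylstannyl)cyclopropyl]methyl 4-methylbenzenesulfonate
Conditions: TsCl, Et3N, DMAP (cat.), CH2Cl2, 0 °C; used crude
Reagents that add atoms: 4-methylbenzenesulfonyl chloride, Cc1ccc(cc1)S(Cl)(=O)=O
Why: Sulfonylation of the primary alcohol under basic, non-ionising conditions that leave the C–Sn bond and the ring untouched.

Step 15
Reactants: 24 [(1S,2R)-2-(tributylstannyl)cyclopropyl]methyl 4-methylbenzenesulfonate; 25 2-(2-bromoethyl)-1,3-dioxolane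
Product: 27 tributyl{(1R,2R)-2-[3-(1,3-dioxolan-2-yl)propyl]cyclopropyl}stannane, via Grignard reagent 26 (not isolated)
Conditions: 25, Mg, THF, ≤ 30 °C; then 24, Li2CuCl4 (5 mol %), THF, −30 → 0 °C
Reagents that add atoms: none
Why: Copper-catalysed coupling of a primary tosylate with a primary alkyl Grignard reagent, an SN2-like displacement by the cuprate that should avoid radical or cationic opening of the cyclopropylmethyl system and does not touch the C–Sn bond or the acetal.

Step 16
Reactants: 27 tributyl{(1R,2R)-2-[3-(1,3-dioxolan-2-yl)propyl]cyclopropyl}stannane; 21 (2Z,4S,5E,10R)-6,10-dimethyl-13-[tri(propan-2-yl)silyl]trideca-2,5-dien-12-yn-4-yl pyridine-2-carboxylate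
Product: 31 2-(3-{(1R,2R)-2-[(2S,3E,5E,10R)-6,10-dimethyl-13-[tri(propan-2-yl)silyl]trideca-3,5-dien-12-yn-2-yl]cyclopropyl}propyl)-1,3-dioxolane, via cyclopropyllithium 28 (not isolated), via cyclopropylmagnesium bromide 29 (not isolated), via cyclopropylcopper 30 (not isolated)
Conditions: 27 (1.5 equiv), n-BuLi (1.4 equiv), THF, −78 → 0 °C; MgBr2·OEt2, −78 °C; CuBr·SMe2, −78 → −40 °C; then 21, THF, −60 → 0 °C; aq. NH4Cl
Reagents that add atoms: none
Why: Proposed new method: tin–lithium exchange gives cyclopropyllithium 28, which holds its configuration because of the high s-character of the exocyclic carbon–metal bond and passes with retention to magnesium (29) and copper (30); MgBr2 held between the pyridine nitrogen and the carbonyl oxygen of 21 weakens the C–O bond, monovalent copper adds to the propenyl alkene on the face opposite the leaving group, and the γ-σ-allyl trivalent copper species reductively eliminates with retention before it can equilibrate, so the C(cyclopropyl)–C(H)(CH3) bond forms at the methyl-bearing propenyl carbon while the alkene moves into conjugation. The closest known reaction type is the copper-mediated anti-SN2′ substitution of secondary allylic picolinates by Grignard-derived alkyl, aryl and alkenyl copper reagents with 1,3-chirality transfer, together with the retentive tin–lithium–copper relay of cyclopropylstannanes; new here is a substituted cyclopropylcopper acting on a dienylic picolinate. No ring is closed. The new methine is controlled by the (4S) carbinol centre of 21: A(1,3) strain of the Z-propenyl group holds the carbinol C–H in the alkene plane, so a single rotamer places the C–O bond perpendicular to the π system, and anti attack on it should give the (S) methine and the E geometry of the new CH=CH at the same time. The step needs γ-selectivity for the propenyl terminus over attack at the carbinol carbon and over the other allylic terminus, which should be secured by the chelating leaving group, by the unhindered CH(CH3) terminus set against the fully substituted C(CH3)(CH2R) terminus, and by the gain of diene conjugation. The cyclopropane centres and the remote methyl centre are spectators.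

Step 17
Reactants: 31 2-(3-{(1R,2R)-2-[(2S,3E,5E,10R)-6,10-dimethyl-13-[tri(propan-2-yl)silyl]trideca-3,5-dien-12-yn-2-yl]cyclopropyl}propyl)-1,3-dioxolane
Product: 32 2-(3-{(1R,2R)-2-[(2S,3E,5E,10R)-6,10-dimethyltrideca-3,5-dien-12-yn-2-yl]cyclopropyl}propyl)-1,3-dioxolane
Conditions: TBAF, THF, 0 °C → rt
Reagents that add atoms: none
Why: Fluoride-mediated protodesilylation of the alkynylsilane; the acetal, the diene and the cyclopropane are inert to fluoride.

Step 18
Reactants: 32 2-(3-{(1R,2R)-2-[(2S,3E,5E,10R)-6,10-dimethyltrideca-3,5-dien-12-yn-2-yl]cyclopropyl}propyl)-1,3-dioxolane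
Product: 33 2-(3-{(1R,2R)-2-[(2S,3E,5E,10R)-13-bromo-6,10-dimethyltrideca-3,5-dien-12-yn-2-yl]cyclopropyl}propyl)-1,3-dioxolane
Conditions: NBS, AgNO3 (10 mol %), acetone, rt, dark
Reagents that add atoms: N-bromosuccinimide, O=C1CCC(=O)N1Br
Why: Silver-catalysed electrophilic bromination of the terminal alkyne through its silver acetylide, which should be much faster than attack of NBS on the diene in dry acetone in the dark.

Step 19
Reactants: 33 2-(3-{(1R,2R)-2-[(2S,3E,5E,10R)-13-bromo-6,10-dimethyltrideca-3,5-dien-12-yn-2-yl]cyclopropyl}propyl)-1,3-dioxolane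
Product: 34 4-{(1R,2R)-2-[(2S,3E,5E,10R)-13-bromo-6,10-dimethyltrideca-3,5-dien-12-yn-2-yl]cyclopropyl}butanal
Conditions: 2 M aq. HCl, THF, 0 °C → rt
Reagents that add atoms: water, O
Why: Acid-catalysed acetal hydrolysis; the bromoalkyne, the cyclopropane (insulated from the diene by the sp3 methine) and the diene should tolerate brief dilute acid at room temperature.

Step 20
Reactants: 34 4-{(1R,2R)-2-[(2S,3E,5E,10R)-13-bromo-6,10-dimethyltrideca-3,5-dien-12-yn-2-yl]cyclopropyl}butanal
Product: 35 4-{(1R,2R)-2-[(2S,3E,5E,10R)-13-bromo-6,10-dimethyltrideca-3,5-dien-12-yn-2-yl]cyclopropyl}butanoic acid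
Conditions: NaClO2, NaH2PO4, 2-methylbut-2-ene, t-BuOH/H2O, 0 °C → rt
Reagents that add atoms: sodium chlorite (NaClO2), [Na+].[O-]Cl=O
Why: Pinnick oxidation of the aldehyde, with 2-methylbut-2-ene trapping HOCl so that the diene and the bromoalkyne are spared; no stereocentre is α to the carbonyl.

**Compound list**

1 | (R)-citronellal, (3R)-3,7-dimethyloct-6-enal | C[C@H](CCC=C(C)C)CC=O | starting material
2 | (4R)-1,1-dibromo-4,8-dimethylnona-1,7-diene | CC(C)=CCC[C@@H](C)CC=C(Br)Br | intermediate
3 | lithium acetylide of (4R)-4,8-dimethylnon-7-en-1-yne | CC(C)=CCC[C@@H](C)CC#C[Li] | intermediate (not isolated)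
4 | [(4R)-4,8-dimethylnon-7-en-1-yn-1-yl]tri(propan-2-yl)silane | CC(C)=CCC[C@@H](C)CC#C[Si](C(C)C)(C(C)C)C(C)C | intermediate
5 | (4R)-4-methyl-7-[tri(propan-2-yl)silyl]hept-6-ynal | O=CCC[C@@H](C)CC#C[Si](C(C)C)(C(C)C)C(C)C | intermediate (not isolated)
6 | (4R)-4-methyl-7-[tri(propan-2-yl)silyl]hept-6-yn-1-ol | OCCC[C@@H](C)CC#C[Si](C(C)C)(C(C)C)C(C)C | intermediate
7 | [(4R)-7-iodo-4-methylhept-1-yn-1-yl]tri(propan-2-yl)silane | ICCC[C@@H](C)CC#C[Si](C(C)C)(C(C)C)C(C)C | intermediate
8 | ethynyl(trimethyl)silane (trimethylsilylacetylene) | C#C[Si](C)(C)C | starting material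
9 | lithium (trimethylsilyl)acetylide | [Li]C#C[Si](C)(C)C | intermediate (not isolated)
10 | trimethyl{(6R)-6-methyl-9-[tri(propan-2-yl)silyl]nona-1,8-diyn-1-yl}silane | C[Si](C)(C)C#CCCC[C@@H](C)CC#C[Si](C(C)C)(C(C)C)C(C)C | intermediate
11 | [(4R)-4-methylnona-1,8-diyn-1-yl]tri(propan-2-yl)silane | C#CCCC[C@@H](C)CC#C[Si](C(C)C)(C(C)C)C(C)C | intermediate
12 | dimethyl{(1E,6R)-2,6-dimethyl-9-[tri(propan-2-yl)silyl]non-1-en-8-yn-1-yl}alumane | C[Al](C)/C=C(\C)CCC[C@@H](C)CC#C[Si](C(C)C)(C(C)C)C(C)C | intermediate (not isolated)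
13 | [(4R,8E)-9-iodo-4,8-dimethylnon-8-en-1-yn-1-yl]tri(propan-2-yl)silane | I/C=C(\C)CCC[C@@H](C)CC#C[Si](C(C)C)(C(C)C)C(C)C | intermediate
14 | but-2-ynoic acid | CC#CC(=O)O | starting material
15 | but-2-ynoic 2-methylpropyl carbonic anhydride | CC#CC(=O)OC(=O)OCC(C)C | intermediate (not isolated)
16 | N-methoxy-N-methylbut-2-ynamide | CC#CC(=O)N(C)OC | intermediate
17 | {(1E,6R)-2,6-dimethyl-9-[tri(propan-2-yl)silyl]non-1-en-8-yn-1-yl}lithium | [Li]/C=C(\C)CCC[C@@H](C)CC#C[Si](C(C)C)(C(C)C)C(C)C | intermediate (not isolated)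
18 | (5E,10R)-6,10-dimethyl-13-[tri(propan-2-yl)silyl]tridec-5-ene-2,12-diyn-4-one | CC#CC(=O)/C=C(\C)CCC[C@@H](C)CC#C[Si](C(C)C)(C(C)C)C(C)C | intermediate
19 | (4R,5E,10R)-6,10-dimethyl-13-[tri(propan-2-yl)silyl]tridec-5-ene-2,12-diyn-4-ol | CC#C[C@H](O)/C=C(\C)CCC[C@@H](C)CC#C[Si](C(C)C)(C(C)C)C(C)C | intermediate
20 | (2Z,4S,5E,10R)-6,10-dimethyl-13-[tri(propan-2-yl)silyl]trideca-2,5-dien-12-yn-4-ol | C/C=C\[C@H](O)/C=C(\C)CCC[C@@H](C)CC#C[Si](C(C)C)(C(C)C)C(C)C | intermediate
21 | (2Z,4S,5E,10R)-6,10-dimethyl-13-[tri(propan-2-yl)silyl]trideca-2,5-dien-12-yn-4-yl pyridine-2-carboxylate | C/C=C\[C@H](OC(=O)c1ccccn1)/C=C(\C)CCC[C@@H](C)CC#C[Si](C(C)C)(C(C)C)C(C)C | intermediate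
22 | (2E)-3-(tributylstannyl)prop-2-en-1-ol | OC/C=C/[Sn](CCCC)(CCCC)CCCC | starting material
23 | [(1S,2R)-2-(tributylstannyl)cyclopropyl]methanol | CCCC[Sn](CCCC)(CCCC)[C@@H]1C[C@H]1CO | intermediate
24 | [(1S,2R)-2-(tributylstannyl)cyclopropyl]methyl 4-methylbenzenesulfonate | CCCC[Sn](CCCC)(CCCC)[C@@H]1C[C@H]1COS(=O)(=O)c1ccc(C)cc1 | intermediate
25 | 2-(2-bromoethyl)-1,3-dioxolane | BrCCC1OCCO1 | starting material
26 | [2-(1,3-dioxolan-2-yl)ethyl]magnesium bromide | Br[Mg]CCC1OCCO1 | intermediate (not isolated)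
27 | tributyl{(1R,2R)-2-[3-(1,3-dioxolan-2-yl)propyl]cyclopropyl}stannane | CCCC[Sn](CCCC)(CCCC)[C@@H]1C[C@H]1CCCC2OCCO2 | intermediate
28 | {(1R,2R)-2-[3-(1,3-dioxolan-2-yl)propyl]cyclopropyl}lithium | [Li][C@@H]1C[C@H]1CCCC2OCCO2 | intermediate (not isolated)
29 | bromo{(1R,2R)-2-[3-(1,3-dioxolan-2-yl)propyl]cyclopropyl}magnesium | Br[Mg][C@@H]1C[C@H]1CCCC2OCCO2 | intermediate (not isolated)
30 | {(1R,2R)-2-[3-(1,3-dioxolan-2-yl)propyl]cyclopropyl}copper (as its MgBr2 complex) | [Cu][C@@H]1C[C@H]1CCCC2OCCO2 | intermediate (not isolated)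
31 | 2-(3-{(1R,2R)-2-[(2S,3E,5E,10R)-6,10-dimethyl-13-[tri(propan-2-yl)silyl]trideca-3,5-dien-12-yn-2-yl]cyclopropyl}propyl)-1,3-dioxolane | C/C(=C\C=C\[C@H](C)[C@@H]1C[C@H]1CCCC2OCCO2)CCC[C@@H](C)CC#C[Si](C(C)C)(C(C)C)C(C)C | intermediate
32 | 2-(3-{(1R,2R)-2-[(2S,3E,5E,10R)-6,10-dimethyltrideca-3,5-dien-12-yn-2-yl]cyclopropyl}propyl)-1,3-dioxolane | C/C(=C\C=C\[C@H](C)[C@@H]1C[C@H]1CCCC2OCCO2)CCC[C@@H](C)CC#C | intermediate
33 | 2-(3-{(1R,2R)-2-[(2S,3E,5E,10R)-13-bromo-6,10-dimethyltrideca-3,5-dien-12-yn-2-yl]cyclopropyl}propyl)-1,3-dioxolane | C/C(=C\C=C\[C@H](C)[C@@H]1C[C@H]1CCCC2OCCO2)CCC[C@@H](C)CC#CBr | intermediate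
34 | 4-{(1R,2R)-2-[(2S,3E,5E,10R)-13-bromo-6,10-dimethyltrideca-3,5-dien-12-yn-2-yl]cyclopropyl}butanal | C/C(=C\C=C\[C@H](C)[C@@H]1C[C@H]1CCCC=O)CCC[C@@H](C)CC#CBr | intermediate
35 | 4-{(1R,2R)-2-[(2S,3E,5E,10R)-13-bromo-6,10-dimethyltrideca-3,5-dien-12-yn-2-yl]cyclopropyl}butanoic acid (CNP0116210.1) | C/C(=C\C=C\[C@H](C)[C@@H]1C[C@H]1CCCC(=O)O)CCC[C@@H](C)CC#CBr | target

**Step count**

Total: 20 steps. Longest linear sequence: 16 steps from (R)-citronellal (steps 1–7, 9–12, 16–20).

**Steps most likely to fail**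

1. Step 16. The secondary cyclopropyl group may transfer sluggishly from copper, substitution may occur at the carbinol carbon or at the other allylic terminus, or the bis-allylic ester may ionise so that chirality transfer is lost. The fallback sets the same methine by auxiliary-controlled enolate methylation and closes the diene by an sp2–sp2 coupling; it sets out from stannane 27 (and uses iodide 13) and comes back at 31.
   - Tin–lithium exchange of 27 (n-BuLi, THF) to 28 and opening of oxirane would give 2-{trans-2-[3-(1,3-dioxolan-2-yl)propyl]cyclopropyl}ethan-1-ol F1.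
   - TEMPO/NaOCl/NaClO2 at pH 6.7 would give the corresponding acetic acid F2.
   - Pivaloyl chloride/Et3N would form the mixed pivalic anhydride F3 in the flask, which acylates lithiated (R)-4-benzyl-1,3-oxazolidin-2-one to the imide F4.
   - NaN(SiMe3)2 then MeI at −78 °C should methylate the Z-enolate on the face away from the benzyl group (Evans alkylation) to give the (2R)-propanoyl imide F5.
   - LiBH4 would release the (2R)-propanol F6, and Dess–Martin periodinane would give the (2R)-propanal F7.
   - Takai-type boryl olefination (CrCl2, LiI, Cl2CHBpin, THF) would give the (E)-alkenylboronate F8.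
   - Suzuki–Miyaura coupling of F8 with 13 (Pd(PPh3)4, aq. K3PO4, THF), with retention of both alkene geometries, would return to 31.

2. Step 15. The stannyl-substituted cyclopropylmethyl sulfonate may ionise and fragment, or the ring may open during the coupling. The fallback attaches the three carbons by carbonyl olefination; it sets out from alcohol 23 (and bromide 25) and comes back at 27.
   - Dess–Martin oxidation of 23 would give trans-2-(tributylstannyl)cyclopropane-1-carbaldehyde F9.
   - Bromide 25 and PPh3 (MeCN, reflux) would give [2-(1,3-dioxolan-2-yl)ethyl]triphenylphosphonium bromide F10.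
   - NaN(SiMe3)2 would convert F10 into the phosphorus ylide F11, which in a Wittig reaction with F9 should give the Z-alkenylcyclopropane F12.
   - Diimide (2-nitrobenzenesulfonohydrazide, Et3N) would saturate the disubstituted alkene without touching the ring or the C–Sn bond and return to 27.

3. Step 10. Facial discrimination may be poor because both ketone substituents are unsaturated. The fallback replaces catalyst control by a kinetic resolution; it sets out from ynone 18 and comes back at 19.
   - Luche reduction (NaBH4, CeCl3·7H2O, MeOH, −78 °C) would give the alcohol as a mixture of both C4 epimers F13.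
   - Lipase-catalysed acylation (Burkholderia cepacia lipase, vinyl acetate, hexane) should, by the empirical size rule for secondary alcohols, acetylate the (4S) epimer to the acetate F14 and leave the (4R) alcohol, which is 19.
   - F14 can be recycled to 18 by methanolysis and MnO2 oxidation.

**Further compounds**

F1 | step 16 | 2-{trans-2-[3-(1,3-dioxolan-2-yl)propyl]cyclopropyl}ethan-1-ol (ring configuration as in 27) | OCC[C@@H]1C[C@H]1CCCC2OCCO2
F2 | step 16 | 2-{trans-2-[3-(1,3-dioxolan-2-yl)propyl]cyclopropyl}acetic acid | OC(=O)C[C@@H]1C[C@H]1CCCC2OCCO2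
F3 | step 16 | mixed anhydride of F2 with 2,2-dimethylpropanoic acid | CC(C)(C)C(=O)OC(=O)C[C@@H]1C[C@H]1CCCC2OCCO2
F4 | step 16 | (4R)-4-benzyl-3-(2-{trans-2-[3-(1,3-dioxolan-2-yl)propyl]cyclopropyl}acetyl)-1,3-oxazolidin-2-one | O=C(C[C@@H]1C[C@H]1CCCC2OCCO2)N3[C@H](Cc4ccccc4)COC3=O
F5 | step 16 | (4R)-4-benzyl-3-[(2R)-2-{trans-2-[3-(1,3-dioxolan-2-yl)propyl]cyclopropyl}propanoyl]-1,3-oxazolidin-2-one | O=C([C@H](C)[C@@H]1C[C@H]1CCCC2OCCO2)N3[C@H](Cc4ccccc4)COC3=O
F6 | step 16 | (2R)-2-{trans-2-[3-(1,3-dioxolan-2-yl)propyl]cyclopropyl}propan-1-ol | OC[C@H](C)[C@@H]1C[C@H]1CCCC2OCCO2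
F7 | step 16 | (2R)-2-{trans-2-[3-(1,3-dioxolan-2-yl)propyl]cyclopropyl}propanal | O=C[C@H](C)[C@@H]1C[C@H]1CCCC2OCCO2
F8 | step 16 | 2-[(1E,3S)-3-{trans-2-[3-(1,3-dioxolan-2-yl)propyl]cyclopropyl}but-1-en-1-yl]-4,4,5,5-tetramethyl-1,3,2-dioxaborolane | CC1(C)OB(/C=C/[C@H](C)[C@@H]2C[C@H]2CCCC3OCCO3)OC1(C)C
F9 | step 15 | trans-2-(tributylstannyl)cyclopropane-1-carbaldehyde (ring configuration as in 23) | CCCC[Sn](CCCC)(CCCC)[C@@H]1C[C@H]1C=O
F10 | step 15 | [2-(1,3-dioxolan-2-yl)ethyl]triphenylphosphonium bromide | [Br-].c1ccccc1[P+](CCC2OCCO2)(c3ccccc3)c4ccccc4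
F11 | step 15 | [2-(1,3-dioxolan-2-yl)ethylidene]triphenylphosphorane | c1ccccc1P(=CCC2OCCO2)(c3ccccc3)c4ccccc4
F12 | step 15 | tributyl{trans-2-[(1Z)-3-(1,3-dioxolan-2-yl)prop-1-en-1-yl]cyclopropyl}stannane | CCCC[Sn](CCCC)(CCCC)[C@@H]1C[C@H]1/C=C\CC2OCCO2
F13 | step 10 | (5E,10R)-6,10-dimethyl-13-[tri(propan-2-yl)silyl]tridec-5-ene-2,12-diyn-4-ol, mixture of both C4 epimers | CC#CC(O)/C=C(\C)CCC[C@@H](C)CC#C[Si](C(C)C)(C(C)C)C(C)C
F14 | step 10 | (4S,5E,10R)-6,10-dimethyl-13-[tri(propan-2-yl)silyl]tridec-5-ene-2,12-diyn-4-yl acetate | CC#C[C@@H](OC(C)=O)/C=C(\C)CCC[C@@H](C)CC#C[Si](C(C)C)(C(C)C)C(C)C
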